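**Retrosynthetic overview**
- Rings: A is the para-disubstituted ring, B the 3-hydroxyphenyl ring, C the trisubstituted ring and D the 3-methoxyphenyl ring. The route rests on ring B. Its oxygen on B3 is 1,3 to the chain carbon B1, and the CH between them (B2) is bare. This is the pattern of a 6-alkylsalicylic acid that has lost its B2 carboxyl, so ring B is traced back through the salicylate to a 2-oxocyclohex-3-enecarboxylate.
- Key disconnection: B1–B2 (conjugate addition) and B4–B5 (aldol condensation). This splits the cyclohexenone into ethyl acetoacetate (B2, B3, B4 and the ester) and an (E)-5-arylpent-2-enal (B1, B6, B5) that already carries rings A, C and D.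
- The enal comes from an aryl iodide by Heck reaction with allyl alcohol and a two-carbon Wittig homologation. The A–O–C ether comes from a Chan–Lam coupling and the C–D bibenzyl from a B-alkyl Suzuki coupling. The ring C oxygen pattern comes from 5-bromosalicylaldehyde by benzylation and Baeyer–Villiger oxidation.
- Ring order: C, D and A are bought as arenes and joined in that order, and ring B is the only ring built, last. The B3 oxygen arrives as a ketone and the ring D oxygen is methylated from the start, so no step has to distinguish the two meta-oxygenated termini.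

Key step: step 7

Abbreviation: Ar* = 4-{2-(benzyloxy)-5-[2-(3-methoxyphenyl)ethyl]phenoxy}phenyl. This is ring A, joined through oxygen to ring C, which carries OBn and the CH2CH2–ring D arm.

Assumption: the target has no stereocentre. The sp3 centres made in the key step are racemic and unassigned, so their SMILES carry no descriptors. All of them vanish on aromatization.

**Step 1**
Reactants: 1 5-bromosalicylaldehyde
Product: 2 2-(benzyloxy)-5-bromobenzaldehyde
Conditions: BnBr (1.1 equiv), K2CO3 (1.5 equiv), DMF, rt → 50 °C
Reagents that add atoms: benzyl bromide, BrCc1ccccc1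
Why: Williamson etherification of the acidic phenol with a primary benzylic bromide is unambiguous, and the benzyl group masks the future ring C hydroxyl until the last step.

**Step 2**
Reactants: 2 2-(benzyloxy)-5-bromobenzaldehyde
Product: 4 2-(benzyloxy)-5-bromophenol, via aryl formate 3 (not isolated)
Conditions: mCPBA (1.4 equiv), CH2Cl2, rt; then NaOH, MeOH–H2O, 0 °C → rt; HCl work-up
Reagents that add atoms: mCPBA (3-chloroperoxybenzoic acid), OOC(=O)c1cccc(Cl)c1
Why: In this Baeyer–Villiger oxidation of Dakin type the ortho-alkoxy group makes aryl migration faster than hydride migration, so the formyl carbon leaves as formate and its ring carbon becomes the phenol site meta to bromine; a peracid is used because the alkaline peroxide Dakin reaction needs a free ortho or para hydroxyl.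

**Step 3**
Reactants: 4 2-(benzyloxy)-5-bromophenol; 5 3-vinylanisole
Product: 7 2-(benzyloxy)-5-[2-(3-methoxyphenyl)ethyl]phenol, via alkylborane 6 (not isolated)
Conditions: 5 (1.3 equiv), 9-BBN-H (1.3 equiv), THF, 0 °C → rt; then 4, Pd(OAc)2 (3 mol %), SPhos (6 mol %), 3 M aq K3PO4 (4 equiv), THF, 65 °C
Reagents that add atoms: none
Why: Anti-Markovnikov hydroboration of the styrene followed by B-alkyl Suzuki–Miyaura coupling joins the primary sp3 carbon to the aryl bromide, the extra phosphate carrying the free phenol through as its phenoxide and the electron-rich biaryl phosphine offsetting the electron-rich bromide.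

**Step 4**
Reactants: 7 2-(benzyloxy)-5-[2-(3-methoxyphenyl)ethyl]phenol; 8 4-iodophenylboronic acid
Product: 9 1-(benzyloxy)-2-(4-iodophenoxy)-4-[2-(3-methoxyphenyl)ethyl]benzene (Ar*–I)
Conditions: 8 (2 equiv), Cu(OAc)2 (1 equiv), pyridine (5 equiv), 4 Å MS, CH2Cl2, dry air, rt
Reagents that add atoms: none
Why: Chan–Lam O-arylation proceeds at room temperature through a transient trivalent copper aryl phenoxide, conditions that leave a C–I bond untouched, so the iodide survives as the handle for step 5.

**Step 5**
Reactants: 9 Ar*–I; 10 allyl alcohol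
Product: 11 3-Ar*-propanal
Conditions: 10 (1.5 equiv), Pd(OAc)2 (5 mol %), Bu4NCl (1 equiv), NaHCO3 (2.5 equiv), DMF, 45 °C
Reagents that add atoms: none
Why: In this Heck arylation under ligand-free phase-transfer conditions, carbopalladation at the terminal alkene carbon, β-hydride elimination toward the carbinol carbon and tautomerization should give the saturated 3-arylpropanal directly.

**Step 6**
Reactants: 11 3-Ar*-propanal; 12 (triphenylphosphoranylidene)acetaldehyde
Product: 13 (E)-5-Ar*-pent-2-enal
Conditions: 12 (1.2 equiv), toluene, 80 °C
Reagents that add atoms: none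
Why: Wittig formylolefination with the stabilized ylide is E-selective, and the conjugated product aldehyde is less electrophilic than 11, which limits a second homologation.

**Step 7**
Reactants: 13 (E)-5-Ar*-pent-2-enal; 14 ethyl acetoacetate
Product: 17 ethyl 2-oxo-6-(2-Ar*-ethyl)cyclohex-3-ene-1-carboxylate (racemic cis/trans mixture in equilibrium with its enol), via Michael adduct 15 (not isolated), via aldol 16 (not isolated)
Conditions: 14 (1.1 equiv), NaOEt (0.15 equiv), EtOH–THF, 0 °C → rt; solvent exchange; TsOH·H2O (0.3 equiv), toluene, 80 °C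
Reagents that add atoms: none
Why: Catalytic ethoxide ionizes only the doubly activated CH2 of 14, and this soft, stabilized enolate adds to the β-carbon of 13 to form B1–B2 and the keto aldehyde 15, attack at the formyl carbon being reversible under alkoxide catalysis and draining into the conjugate adduct. Proton exchange then gives the methyl ketone enolate of 15, which closes ring B on the freed aldehyde by a 6-(enolendo)-exo-trig aldol addition (both enolate carbons, B3 and B4, lie in the new ring, a favoured mode at ring size six) to form B4–B5 in 16, and acid-catalysed loss of water puts the B4=B5 double bond in conjugation with the B3 ketone in 17. The closest known reaction type is the alkoxide-catalysed Michael–aldol (Robinson-type) annulation of acetoacetic esters with 2-alkenals, which gives 6-alkyl-2-oxocyclohex-3-enecarboxylates. The centres at B1 and B2 (and B5 in 16) form racemic and without control, B2 equilibrating through the enol toward the trans isomer, and none needs control because step 8 flattens all of them. The step needs site and order selectivity (central carbon before methyl carbon, 1,4 before 1,2), which the acidity gap between the two acetoacetate positions secures, while the sub-stoichiometric base, buffered by the slight excess of 14, stays too weak to deprotonate the γ-CH2 of 13. Low temperature and nearly equimolar 14 hold back a second conjugate addition to 17.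

**Step 8**
Reactants: 17 ethyl 2-oxo-6-(2-Ar*-ethyl)cyclohex-3-ene-1-carboxylate
Product: 20 ethyl 2-hydroxy-6-(2-Ar*-ethyl)benzoate, via selenide 18 (not isolated), via selenoxide 19 (not isolated)
Conditions: NaH (1.1 equiv), THF, 0 °C; PhSeCl (1.1 equiv), 0 °C; then 30 % H2O2 (excess), CH2Cl2, 0 °C → rt
Reagents that add atoms: none
Why: In this selenoxide syn-elimination the β-keto ester enolate is selenenylated at B2 on the face away from the B1 side chain, which puts selenium cis to B1–H, so oxidation to 19 triggers elimination across B1–B2 to a cross-conjugated dienone that tautomerizes at once to the hydrogen-bonded salicylate; this mild sequence is preferred to a high-potential quinone such as DDQ, which is known to dehydrogenate para-oxygenated bibenzyl bridges of the kind present twice in 17.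

**Step 9**
Reactants: 20 ethyl 2-hydroxy-6-(2-Ar*-ethyl)benzoate
Product: 21 2-hydroxy-6-(2-Ar*-ethyl)benzoic acid
Conditions: KOH (10 equiv), DMSO–H2O (4:1), 100 °C; then 1 M HCl
Reagents that add atoms: potassium hydroxide, [K+].[OH-]
Why: Saponification of a benzoate flanked by two ortho groups is slow, so poorly solvated hydroxide in hot aqueous DMSO is used, and every other function in 20 is an aryl, methyl or benzyl ether that is inert to base.

**Step 10**
Reactants: 21 2-hydroxy-6-(2-Ar*-ethyl)benzoic acid
Product: 22 3-(2-Ar*-ethyl)phenol
Conditions: Ag2CO3 (10 mol %), AcOH (5 mol %), DMSO, 120 °C, N2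
Reagents that add atoms: none
Why: Silver-catalysed protodecarboxylation works best on benzoic acids with ortho heteroatom substituents and two ortho groups, as in 21, and the purely thermal loss of CO2 typical of 6-alkylsalicylic acids runs in the same direction.

**Step 11**
Reactants: 22 3-(2-Ar*-ethyl)phenol
Product: 23 2-{4-[2-(3-hydroxyphenyl)ethyl]phenoxy}-4-[2-(3-methoxyphenyl)ethyl]phenol (target)
Conditions: H2 (1 atm), Pd/C (10 wt %), EtOAc–EtOH, rt
Reagents that add atoms: none
Why: Catalytic hydrogenolysis cleaves only the benzylic C–O bond, since the diaryl ether, the methyl ether and the saturated bridges are not reducible under these conditions.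

**Compound list**
1 | 5-bromosalicylaldehyde | O=Cc1cc(Br)ccc1O | starting material
2 | 2-(benzyloxy)-5-bromobenzaldehyde | O=Cc1cc(Br)ccc1OCc1ccccc1 | intermediate
3 | 2-(benzyloxy)-5-bromophenyl formate | O=COc1cc(Br)ccc1OCc1ccccc1 | intermediate
4 | 2-(benzyloxy)-5-bromophenol | Oc1cc(Br)ccc1OCc1ccccc1 | intermediate
5 | 3-vinylanisole | C=Cc1cccc(OC)c1 | starting material
6 | 9-[2-(3-methoxyphenyl)ethyl]-9-borabicyclo[3.3.1]nonane | COc1cccc(CCB2C3CCCC2CCC3)c1 | intermediate
7 | 2-(benzyloxy)-5-[2-(3-methoxyphenyl)ethyl]phenol | COc1cccc(CCc2ccc(OCc3ccccc3)c(O)c2)c1 | intermediate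
8 | 4-iodophenylboronic acid | OB(O)c1ccc(I)cc1 | starting material
9 | 1-(benzyloxy)-2-(4-iodophenoxy)-4-[2-(3-methoxyphenyl)ethyl]benzene (Ar*–I) | COc1cccc(CCc2ccc(OCc3ccccc3)c(Oc3ccc(I)cc3)c2)c1 | intermediate
10 | allyl alcohol | C=CCO | starting material
11 | 3-(4-{2-(benzyloxy)-5-[2-(3-methoxyphenyl)ethyl]phenoxy}phenyl)propanal | COc1cccc(CCc2ccc(OCc3ccccc3)c(Oc3ccc(CCC=O)cc3)c2)c1 | intermediate
12 | (triphenylphosphoranylidene)acetaldehyde | O=CC=P(c1ccccc1)(c1ccccc1)c1ccccc1 | starting material
13 | (2E)-5-(4-{2-(benzyloxy)-5-[2-(3-methoxyphenyl)ethyl]phenoxy}phenyl)pent-2-enal | COc1cccc(CCc2ccc(OCc3ccccc3)c(Oc3ccc(CC/C=C/C=O)cc3)c2)c1 | intermediate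
14 | ethyl acetoacetate | CCOC(=O)CC(C)=O | starting material
15 | ethyl 2-acetyl-3-(2-oxoethyl)-5-Ar*-pentanoate (diastereomer mixture) | COc1cccc(CCc2ccc(OCc3ccccc3)c(Oc3ccc(CCC(CC=O)C(C(C)=O)C(=O)OCC)cc3)c2)c1 | intermediate
16 | ethyl 4-hydroxy-2-oxo-6-(2-Ar*-ethyl)cyclohexane-1-carboxylate (diastereomer mixture) | COc1cccc(CCc2ccc(OCc3ccccc3)c(Oc3ccc(CCC4CC(O)CC(=O)C4C(=O)OCC)cc3)c2)c1 | intermediate
17 | ethyl 2-oxo-6-(2-Ar*-ethyl)cyclohex-3-ene-1-carboxylate (diastereomer mixture) | COc1cccc(CCc2ccc(OCc3ccccc3)c(Oc3ccc(CCC4CC=CC(=O)C4C(=O)OCC)cc3)c2)c1 | intermediate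
18 | ethyl 2-oxo-1-(phenylselanyl)-6-(2-Ar*-ethyl)cyclohex-3-ene-1-carboxylate | COc1cccc(CCc2ccc(OCc3ccccc3)c(Oc3ccc(CCC4CC=CC(=O)C4([Se]c5ccccc5)C(=O)OCC)cc3)c2)c1 | intermediate
19 | ethyl 2-oxo-1-(phenylseleninyl)-6-(2-Ar*-ethyl)cyclohex-3-ene-1-carboxylate | COc1cccc(CCc2ccc(OCc3ccccc3)c(Oc3ccc(CCC4CC=CC(=O)C4([Se](=O)c5ccccc5)C(=O)OCC)cc3)c2)c1 | intermediate
20 | ethyl 2-hydroxy-6-(2-Ar*-ethyl)benzoate | COc1cccc(CCc2ccc(OCc3ccccc3)c(Oc3ccc(CCc4cccc(O)c4C(=O)OCC)cc3)c2)c1 | intermediate
21 | 2-hydroxy-6-(2-Ar*-ethyl)benzoic acid | COc1cccc(CCc2ccc(OCc3ccccc3)c(Oc3ccc(CCc4cccc(O)c4C(=O)O)cc3)c2)c1 | intermediate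
22 | 3-(2-Ar*-ethyl)phenol | COc1cccc(CCc2ccc(OCc3ccccc3)c(Oc3ccc(CCc4cccc(O)c4)cc3)c2)c1 | intermediate
23 | 2-{4-[2-(3-hydroxyphenyl)ethyl]phenoxy}-4-[2-(3-methoxyphenyl)ethyl]phenol | COc1cccc(CCc2ccc(O)c(Oc3ccc(CCc4cccc(O)c4)cc3)c2)c1 | target

**Step count and risks**

Total step count: 11. Longest linear sequence: 11 steps (1 → 23). All other building blocks are commercial and enter directly.

**Step 7** is the most likely to fail.
- What may go wrong: attack at the formyl carbon followed by irreversible dehydration (the Knoevenagel path), base-induced self-condensation of the enal through its γ-position, or a second conjugate addition of acetoacetate to the new enone. Any of these would erode the annulation.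
- Fallback: ring B is bought instead of built. It sets out from iodide 9, which is coupled with commercial 3-ethynylphenol under Sonogashira conditions (Pd(PPh3)2Cl2, CuI, Et3N, THF, rt) to the diarylalkyne 3-(Ar*-ethynyl)phenol F1. Hydrogenation over Pd/C (H2, EtOAc–EtOH, rt) should saturate the triple bond and cleave the benzyl ether in the same operation. The fallback comes back to the route at target 23.

**Step 8** comes second.
- What may go wrong: selenenylation on the face that leaves selenium trans to B1–H would block the syn-elimination, and the seleninic acid and peroxide mixture could over-oxidize the fresh phenol.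
- Fallback: the order of CO2 loss and oxidation is reversed. It sets out from 17, and Krapcho dealkoxycarbonylation (LiCl, wet DMSO, 150 °C) should give 5-(2-Ar*-ethyl)cyclohex-2-en-1-one F2. This is aromatized by palladium-catalysed aerobic dehydrogenation (Pd(O2CCF3)2 (5 mol %), 2-(dimethylamino)pyridine, TsOH, O2 (1 atm), DMSO, 80 °C), a method established for turning 5-substituted cyclohexenones into meta-substituted phenols. The fallback comes back to the route at 22, so steps 9 and 10 fall away.

**Step 4** comes third.
- What may go wrong: protodeboronation, oxidative hydroxylation and homocoupling of the boronic acid may outrun O-arylation of the ortho-substituted phenol.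
- Fallback: the aryl donor is changed from a boronic acid to an aryl halide. It sets out from 7, which undergoes an Ullmann-type coupling with 1,4-diiodobenzene (3 equiv; CuI (10 mol %), N,N-dimethylglycine (30 mol %), Cs2CO3, dioxane, 90 °C). The excess of diiodide suppresses double coupling. The fallback comes back to the route at 9 and makes no compound outside the list (F0).

**Further compounds**
F1 | step 7 | 3-[(4-{2-(benzyloxy)-5-[2-(3-methoxyphenyl)ethyl]phenoxy}phenyl)ethynyl]phenol | COc1cccc(CCc2ccc(OCc3ccccc3)c(Oc3ccc(C#Cc4cccc(O)c4)cc3)c2)c1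
F2 | step 8 | 5-(2-Ar*-ethyl)cyclohex-2-en-1-one (racemic) | COc1cccc(CCc2ccc(OCc3ccccc3)c(Oc3ccc(CCC4CC=CC(=O)C4)cc3)c2)c1
F0 | step 4 | none | none
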